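**Retrosynthetic overview**

1. Ring labels: A = 3‑hydroxy‑4‑aryloxyphenyl, B = meta‑linked ether ring, C = para‑linked ether ring, D = 4‑hydroxy‑3‑aryloxyphenyl. All four benzene rings are bought, so the 20‑membered macrocycle is the only ring formed, and it is formed last.
2. 15 ⇐ 14: one hydrogenolysis removes one Br, two Cl and the benzyl ether.
3. 14 ⇐ 12: the macrocycle is closed at the ring C–O–ring D diaryl ether by oxidative phenol coupling (Tl(III), then Zn). This is the bond made by the biosynthetic phenol coupling, not a bibenzyl C–C bond. The dibromophenol D is the carbon partner and the dichlorophenol C the oxygen partner.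
4. 12 ⇐ 10: both CH2CH2 bridges come from stilbenes (one diimide reduction, then ortho‑bromination of ring D). Ring D is added by Heck coupling of 9 with styrene 8, and ring C by decarboxylative Knoevenagel condensation of 1 with 2.
5. The ring A–O–ring B ether is made early by SNAr of phenol 4 on fluoro‑aldehyde 6, whose formyl group then becomes the A–D bridge.

Assumption: 15 has no stereocentre and its 20‑membered ring is taken as conformationally mobile (no stable atropisomer), so it is achiral and no step has to set configuration.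

**Route**

Step 1
Reactants: 1 3,5-dichloro-4-hydroxybenzaldehyde; 2 (3-hydroxyphenyl)acetic acid
Product: 4 2,6-dichloro-4-[(E)-2-(3-hydroxyphenyl)ethenyl]phenol, via alpha-arylcinnamic acid 3 (not isolated)
Conditions: piperidine (2 equiv), N-methylimidazole (1 equiv), PEG-200, 150 °C (microwave), 30 min
Reagents that add atoms: none
Why: Perkin-type Knoevenagel condensation of the arylacetic acid with the 4-hydroxybenzaldehyde gives acid 3, which loses CO2 through its p-quinone methide tautomer (a path open only to 4-hydroxycinnamic acids) to give the thermodynamic E-stilbene; no stereocentre is formed.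

Step 2
Reactants: 5 4-fluoro-3-hydroxybenzaldehyde; 4 2,6-dichloro-4-[(E)-2-(3-hydroxyphenyl)ethenyl]phenol
Product: 7 3-(benzyloxy)-4-{3-[(E)-2-(3,5-dichloro-4-hydroxyphenyl)ethenyl]phenoxy}benzaldehyde, via 3-(benzyloxy)-4-fluorobenzaldehyde 6 (not isolated)
Conditions: BnBr (1.0 equiv), K2CO3, DMF, rt, 3 h; then 4 (1.1 equiv), K2CO3 (2.5 equiv), 110 °C
Reagents that add atoms: benzyl bromide, BrCc1ccccc1
Why: Williamson O-benzylation gives 6, and the unhindered ring-B phenoxide of 4 (pKa about 10) then displaces the fluoride para to the formyl group by SNAr (Meisenheimer complex) much faster than the hindered, weakly nucleophilic 2,6-dichlorophenoxide (pKa about 7).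

Step 3
Reactants: 7 3-(benzyloxy)-4-{3-[(E)-2-(3,5-dichloro-4-hydroxyphenyl)ethenyl]phenoxy}benzaldehyde
Product: 8 4-[(E)-2-{3-[2-(benzyloxy)-4-ethenylphenoxy]phenyl}ethenyl]-2,6-dichlorophenol
Conditions: Ph3PCH3Br (1.3 equiv), KOt-Bu (2.4 equiv), THF, 0 °C → rt
Reagents that add atoms: methyltriphenylphosphonium bromide, C[P+](c1ccccc1)(c1ccccc1)c1ccccc1.[Br-]
Why: Wittig methylenation of the aryl aldehyde with Ph3P=CH2, the extra equivalent of base only holding the dichlorophenol as its inert phenoxide.

Step 4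
Reactants: 8 4-[(E)-2-{3-[2-(benzyloxy)-4-ethenylphenoxy]phenyl}ethenyl]-2,6-dichlorophenol; 9 4-iodophenol
Product: 10 4-[(E)-2-(3-{2-(benzyloxy)-4-[(E)-2-(4-hydroxyphenyl)ethenyl]phenoxy}phenyl)ethenyl]-2,6-dichlorophenol
Conditions: Pd(OAc)2 (5 mol%), P(o-tol)3 (10 mol%), Et3N, DMF, 90 °C
Reagents that add atoms: none
Why: Mizoroki–Heck arylation of the terminal styrene by the aryl iodide (syn insertion, syn β-hydride elimination) gives the E-stilbene, while the aryl chlorides and the internal stilbene do not react under these conditions.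

Step 5
Reactants: 10 4-[(E)-2-(3-{2-(benzyloxy)-4-[(E)-2-(4-hydroxyphenyl)ethenyl]phenoxy}phenyl)ethenyl]-2,6-dichlorophenol
Product: 11 4-[2-(3-{2-(benzyloxy)-4-[2-(4-hydroxyphenyl)ethyl]phenoxy}phenyl)ethyl]-2,6-dichlorophenol
Conditions: TsNHNH2 (10 equiv), NaOAc (12 equiv), THF–H2O, reflux
Reagents that add atoms: none
Why: Diimide generated in situ transfers H2 concertedly to both stilbene C=C bonds and cannot cleave aryl–Cl bonds or the benzyl ether, which catalytic hydrogenation would put at risk.

Step 6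
Reactants: 11 4-[2-(3-{2-(benzyloxy)-4-[2-(4-hydroxyphenyl)ethyl]phenoxy}phenyl)ethyl]-2,6-dichlorophenol
Product: 12 4-[2-(3-(benzyloxy)-4-{3-[2-(3,5-dichloro-4-hydroxyphenyl)ethyl]phenoxy}phenyl)ethyl]-2,6-dibromophenol
Conditions: NBS (2.05 equiv), i-Pr2NH (0.2 equiv), CH2Cl2, 0 °C
Reagents that add atoms: N-bromosuccinimide, O=C1CCC(=O)N1Br
Why: Amine-catalysed ortho-bromination of a phenol with NBS (electrophilic aromatic substitution) hits only ring D, the one ring with free positions ortho to a free OH; ring C is blocked by Cl and the aryl ether rings A and B react far more slowly.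

Step 7
Reactants: 12 4-[2-(3-(benzyloxy)-4-{3-[2-(3,5-dichloro-4-hydroxyphenyl)ethyl]phenoxy}phenyl)ethyl]-2,6-dibromophenol
Product: 14 bromo-dichloro O-benzyl macrocycle (15 as its ring-A benzyl ether plus Br ortho to the ring-D OH plus Cl on both carbons ortho to the ring-C ether O), via quinol methyl ether dienone 13 (not isolated)
Conditions: Tl(NO3)3·3H2O (3 equiv), MeOH–THF (9:1), 1 mM, −20 → 0 °C; then Zn, AcOH, rt
Reagents that add atoms: methanol, CO (its CH3O group is in intermediate 13 only and is lost again before 14)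
Why: Thallium(III) oxidative phenol coupling of the Yamamura–Evans type: Tl(III) oxidises the dibromophenol D (lower oxidation potential, better leaving group) to a phenoxonium ion, the ring-C dichlorophenol oxygen adds at its ortho carbon with loss of bromide, methanol traps the para position as quinol ether 13, and zinc reduces 13 back to the phenol, so the aryl ether ends up ortho to the ring-D OH as in the biosynthetic coupling, with the halogens blocking ortho C–C coupling and high dilution favouring the 20-membered ring.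

Step 8
Reactants: 14 bromo-dichloro O-benzyl macrocycle
Product: 15 target macrocycle CNP0329842.0
Conditions: H2 (3 atm), 10% Pd/C, Et3N (5 equiv), MeOH–THF, 40 °C
Reagents that add atoms: none
Why: Pd-catalysed hydrogenolysis cleaves the benzyl ether and, with Et3N as acid scavenger, the aryl C–Br and both aryl C–Cl bonds (hydrodehalogenation), leaving the diaryl ethers and phenols untouched.

**Compound list**

1 | 3,5-dichloro-4-hydroxybenzaldehyde | O=Cc1cc(Cl)c(O)c(Cl)c1 | starting material
2 | (3-hydroxyphenyl)acetic acid | OC(=O)Cc1cccc(O)c1 | starting material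
3 | (2E)-3-(3,5-dichloro-4-hydroxyphenyl)-2-(3-hydroxyphenyl)prop-2-enoic acid (not isolated) | OC(=O)/C(c1cccc(O)c1)=C/c1cc(Cl)c(O)c(Cl)c1 | intermediate
4 | 2,6-dichloro-4-[(E)-2-(3-hydroxyphenyl)ethenyl]phenol | Oc1cccc(/C=C/c2cc(Cl)c(O)c(Cl)c2)c1 | intermediate
5 | 4-fluoro-3-hydroxybenzaldehyde | O=Cc1ccc(F)c(O)c1 | starting material
6 | 3-(benzyloxy)-4-fluorobenzaldehyde (not isolated) | O=Cc1ccc(F)c(OCc2ccccc2)c1 | intermediate
7 | 3-(benzyloxy)-4-{3-[(E)-2-(3,5-dichloro-4-hydroxyphenyl)ethenyl]phenoxy}benzaldehyde | O=Cc1ccc(Oc2cccc(/C=C/c3cc(Cl)c(O)c(Cl)c3)c2)c(OCc2ccccc2)c1 | intermediate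
8 | 4-[(E)-2-{3-[2-(benzyloxy)-4-ethenylphenoxy]phenyl}ethenyl]-2,6-dichlorophenol | C=Cc1ccc(Oc2cccc(/C=C/c3cc(Cl)c(O)c(Cl)c3)c2)c(OCc2ccccc2)c1 | intermediate
9 | 4-iodophenol | Oc1ccc(I)cc1 | starting material
10 | 4-[(E)-2-(3-{2-(benzyloxy)-4-[(E)-2-(4-hydroxyphenyl)ethenyl]phenoxy}phenyl)ethenyl]-2,6-dichlorophenol | Oc1ccc(/C=C/c2ccc(Oc3cccc(/C=C/c4cc(Cl)c(O)c(Cl)c4)c3)c(OCc3ccccc3)c2)cc1 | intermediate
11 | 4-[2-(3-{2-(benzyloxy)-4-[2-(4-hydroxyphenyl)ethyl]phenoxy}phenyl)ethyl]-2,6-dichlorophenol | Oc1ccc(CCc2ccc(Oc3cccc(CCc4cc(Cl)c(O)c(Cl)c4)c3)c(OCc3ccccc3)c2)cc1 | intermediate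
12 | 4-[2-(3-(benzyloxy)-4-{3-[2-(3,5-dichloro-4-hydroxyphenyl)ethyl]phenoxy}phenyl)ethyl]-2,6-dibromophenol | Oc1c(Br)cc(CCc2ccc(Oc3cccc(CCc4cc(Cl)c(O)c(Cl)c4)c3)c(OCc3ccccc3)c2)cc1Br | intermediate
13 | macrocyclic quinol methyl ether: ring D as 2-aryloxy-6-bromo-4-methoxy-4-alkylcyclohexa-2,5-dienone, rings A–C as in 14 (racemic at the methoxy-bearing carbon, which is destroyed in the same step; not isolated) | c1ccccc1COc1cc2ccc1Oc1cccc(c1)CCc1cc(Cl)c(c(Cl)c1)OC1=CC(OC)(C=C(Br)C1=O)CC2 | intermediate
14 | bromo-dichloro O-benzyl macrocycle: 15 with OBn in place of the ring-A OH, Br ortho to the ring-D OH (the side away from the ether), and Cl on both ring-C carbons ortho to the ether oxygen | c1ccccc1COc1cc2ccc1Oc1cccc(c1)CCc1cc(Cl)c(c(Cl)c1)Oc1cc(cc(Br)c1O)CC2 | intermediate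
15 | CNP0329842.0, the 20-membered bis(bibenzyl) bis(diaryl ether) with one OH on ring A and one on ring D (achiral) | Oc1cc2ccc1Oc1cccc(c1)CCc1ccc(cc1)Oc1cc(ccc1O)CC2 | target

**Step count and risks**

Total step count: 8. Longest linear sequence: 8 (steps 1 to 8; 5 and 9 are bought).

The three steps most likely to fail are steps 7, 1 and 2.

Step 7 (oxidative macrocyclisation). The open-chain phenol may be trapped as its own quinol ether, or may oligomerise, before the 20-membered ring closes. The fallback sets out from 11. Ring D is iodinated instead of brominated (I2, morpholine, CH2Cl2–MeOH, 0 °C) to give 4-[2-(3-(benzyloxy)-4-{3-[2-(3,5-dichloro-4-hydroxyphenyl)ethyl]phenoxy}phenyl)ethyl]-2,6-diiodophenol F1. The ring is then closed by anodic oxidation (constant current, glassy-carbon anode, LiClO4/MeOH, 1 mM) instead of a metal oxidant, giving the iodo quinol methyl ether dienone F2. This is reduced in the same pot with Zn/AcOH to the iodo-dichloro O-benzyl macrocycle F3. Hydrogenolysis of F3 (H2, Pd/C, Et3N) gives 15, where the fallback comes back to the route. The change is to an electrode-driven coupling of a more easily oxidised phenol with a better leaving group, and it also removes thallium.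

Step 1 (decarboxylative Knoevenagel condensation). The very acidic aldehyde 1 may be too deactivated as its phenoxide, or the decarboxylation may stall. The fallback sets out from 1 and builds the alkene by Wittig olefination instead. Bought 3-hydroxybenzyl alcohol F4 is heated with PPh3·HBr in MeCN to give (3-hydroxybenzyl)triphenylphosphonium bromide F5. Its ylide (KOt-Bu, 3.3 equiv, THF) reacts with 1 to give 4 together with its Z isomer, 2,6-dichloro-4-[(Z)-2-(3-hydroxyphenyl)ethenyl]phenol F6. A catalytic amount of I2 in refluxing heptane–THF converts F6 into the E isomer, so the fallback comes back to the route at 4.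

Step 2 (telescoped benzylation and SNAr). The dichlorophenoxide of 4 may compete, or the electron-rich fluoro-aldehyde may react too slowly with a stilbene phenoxide. The fallback changes the order of bond formation so that the SNAr partner has only one phenol. It sets out from 6, made from 5 as in step 2 but isolated. SNAr of 6 with the phenoxide of 2 (K2CO3, DMSO, 110 °C) gives {3-[2-(benzyloxy)-4-formylphenoxy]phenyl}acetic acid F7. Wittig methylenation (Ph3PCH3Br, KOt-Bu) first removes the aldehyde, so that it cannot self-condense, and gives {3-[2-(benzyloxy)-4-ethenylphenoxy]phenyl}acetic acid F8. Condensation of F8 with 1 under the conditions of step 1 (with BHT) passes through (2E)-2-{3-[2-(benzyloxy)-4-ethenylphenoxy]phenyl}-3-(3,5-dichloro-4-hydroxyphenyl)prop-2-enoic acid F9, which loses CO2 to give 8, where the fallback comes back to the route.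

**Further compounds**

F1 | step 7 | 4-[2-(3-(benzyloxy)-4-{3-[2-(3,5-dichloro-4-hydroxyphenyl)ethyl]phenoxy}phenyl)ethyl]-2,6-diiodophenol | Oc1c(I)cc(CCc2ccc(Oc3cccc(CCc4cc(Cl)c(O)c(Cl)c4)c3)c(OCc3ccccc3)c2)cc1I
F2 | step 7 | iodo quinol methyl ether dienone (13 with I in place of Br; racemic) | c1ccccc1COc1cc2ccc1Oc1cccc(c1)CCc1cc(Cl)c(c(Cl)c1)OC1=CC(OC)(C=C(I)C1=O)CC2
F3 | step 7 | iodo-dichloro O-benzyl macrocycle (14 with I in place of Br) | c1ccccc1COc1cc2ccc1Oc1cccc(c1)CCc1cc(Cl)c(c(Cl)c1)Oc1cc(cc(I)c1O)CC2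
F4 | step 1 | 3-hydroxybenzyl alcohol (bought) | OCc1cccc(O)c1
F5 | step 1 | (3-hydroxybenzyl)triphenylphosphonium bromide | Oc1cccc(C[P+](c2ccccc2)(c2ccccc2)c2ccccc2)c1.[Br-]
F6 | step 1 | 2,6-dichloro-4-[(Z)-2-(3-hydroxyphenyl)ethenyl]phenol | Oc1cccc(/C=C\c2cc(Cl)c(O)c(Cl)c2)c1
F7 | step 2 | {3-[2-(benzyloxy)-4-formylphenoxy]phenyl}acetic acid | OC(=O)Cc1cccc(Oc2ccc(C=O)cc2OCc2ccccc2)c1
F8 | step 2 | {3-[2-(benzyloxy)-4-ethenylphenoxy]phenyl}acetic acid | OC(=O)Cc1cccc(Oc2ccc(C=C)cc2OCc2ccccc2)c1
F9 | step 2 | (2E)-2-{3-[2-(benzyloxy)-4-ethenylphenoxy]phenyl}-3-(3,5-dichloro-4-hydroxyphenyl)prop-2-enoic acid | OC(=O)/C(c1cccc(Oc2ccc(C=C)cc2OCc2ccccc2)c1)=C/c1cc(Cl)c(O)c(Cl)c1
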